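**Plan**
1. The chain is numbered C1 (Z-allylic CH2OH) to C16, with C19 the CH2OH on C7. The C6–C7 oxirane with C19–OH is a 2,3-epoxy-1-ol, the Payne isomer of a C7–C19 oxirane carrying a C6 carbinol.
2. Retrosynthesis cuts C7–O(6) first (Payne shift, back to oxirane 28), then C6–C7 (CrCl2/NiCl2 coupling), C9–C10 (alkenyllithium + glycidyl ether) and C13–C14 (alkenyl Grignard + glycidol).
3. Forward: (S)-glycidol gives the C10–C15 iodide 13; opening of trityl glycidyl ether 14 gives C7–C15; alkyne to 2-iodoalkene 22; coupling with neryl aldehyde 4. The only ring is made on C7–C19 and then moved to C6–C7.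
4. Stereochemistry: C12 and C8 come from the two glycidol series; C6 from oxazaborolidine reduction (6R) followed by Mitsunobu inversion (6S); C7 from Ti/D-(−)-tartrate epoxidation under the 6R hydroxyl, relayed with inversion in the shift.
5. The detour through the 6R carbinol is deliberate: titanium–tartrate epoxidation of a 2-methylene carbinol is erythro-selective, while the shift to the target ring (C5 cis to C19) needs the threo epoxy alcohol.
6. End game: DDQ removes the PMB group, buffered fluoride removes both silyl groups.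

Key step: step 22

Remark: 14 is assumed to be bought as (S)-trityl glycidyl ether, the trityl ether of (R)-glycidol. From 23 on, locants are those of the target chain; the CIP label of C7 changes with the O-substituents although only step 22 alters that centre. TBS = tert-butyldimethylsilyl, PMB = 4-methoxybenzyl, Tr = trityl.

**Route**

Step 1
Reactants: 1 nerol
Product: 2 neryl TBS ether
Conditions: TBSCl, imidazole, DMF, 0 °C to rt
Reagents that add atoms: tert-butyldimethylsilyl chloride, CC(C)(C)[Si](C)(C)Cl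
Why: Silylation of the primary allylic alcohol should be clean and masks O1 so that it cannot direct the later titanium epoxidation.

Step 2
Reactants: 2 neryl TBS ether
Product: 3 (Z)-6,7-epoxy-1-(TBSO)-3,7-dimethyloct-2-ene (racemic)
Conditions: mCPBA (1 equiv), CH2Cl2, −20 °C
Reagents that add atoms: 3-chloroperoxybenzoic acid, OOC(=O)c1cccc(Cl)c1
Why: Prilezhaev epoxidation should prefer the remote trisubstituted alkene because the 2,3-alkene is deactivated by the allylic silyloxy group; the new centre is lost in step 3.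

Step 3
Reactants: 3 (Z)-6,7-epoxy-1-(TBSO)-3,7-dimethyloct-2-ene
Product: 4 (Z)-6-(TBSO)-4-methylhex-4-enal
Conditions: H5IO6, THF/Et2O, 0 °C
Reagents that add atoms: none
Why: Periodic acid opens the oxirane with water at the tertiary carbon and cleaves the resulting glycol (Malaprade-type cleavage), so the added oxygen leaves in acetone and C6 becomes the aldehyde.

Step 4
Reactants: 5 (S)-glycidol; 6 2-methyl-1-propenylmagnesium bromide (2.5 equiv)
Product: 7 (R)-6-methylhept-5-ene-1,2-diol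
Conditions: CuI (10 mol%), THF, −30 to 0 °C; aqueous NH4Cl
Reagents that add atoms: none
Why: Copper-catalysed Grignard opening at the unsubstituted oxirane carbon forms C13–C14 after the first equivalent has deprotonated the hydroxyl; the carbinol centre (later C12) is untouched.

Step 5
Reactants: 7 (R)-6-methylhept-5-ene-1,2-diol
Product: 8 (R)-1,2-bis(TBSO)-6-methylhept-5-ene
Conditions: TBSCl (2.4 equiv), imidazole, DMF, rt
Reagents that add atoms: tert-butyldimethylsilyl chloride, CC(C)(C)[Si](C)(C)Cl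
Why: Exhaustive silylation of a 1,2-diol is routine and sets up selective release of the primary position.

Step 6
Reactants: 8 (R)-1,2-bis(TBSO)-6-methylhept-5-ene
Product: 9 (R)-2-(TBSO)-6-methylhept-5-en-1-ol
Conditions: HF·pyridine, pyridine, THF, 0 °C
Reagents that add atoms: none
Why: Under buffered HF the primary silyl ether is cleaved well before the secondary one (selective desilylation).

Step 7
Reactants: 9 (R)-2-(TBSO)-6-methylhept-5-en-1-ol
Product: 10 (R)-2-(TBSO)-6-methylhept-5-enal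
Conditions: Dess–Martin periodinane, CH2Cl2, 0 °C to rt
Reagents that add atoms: none
Why: Dess–Martin oxidation should give the α-silyloxy aldehyde under near-neutral conditions without epimerisation.

Step 8
Reactants: 10 (R)-2-(TBSO)-6-methylhept-5-enal
Product: 11 (R)-3-(TBSO)-6-methylhept-5-en-1-yne
Conditions: dimethyl (1-diazo-2-oxopropyl)phosphonate, K2CO3, MeOH, 0 °C to rt
Reagents that add atoms: dimethyl (1-diazo-2-oxopropyl)phosphonate, COP(=O)(OC)C(=[N+]=[N-])C(C)=O
Why: Ohira–Bestmann homologation converts the aldehyde into the terminal alkyne under conditions mild enough to keep the α-oxygenated centre.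

Step 9
Reactants: 11 (R)-3-(TBSO)-6-methylhept-5-en-1-yne
Product: 13 (1E,3R)-1-iodo-3-(TBSO)-2,6-dimethylhepta-1,5-diene, via alkenyldimethylalane 12 (not isolated)
Conditions: Me3Al, Cp2ZrCl2 (0.25 equiv), CH2Cl2, 0 °C to rt; then I2, THF, −30 °C
Reagents that add atoms: trimethylaluminium, C[Al](C)C; iodine, II
Why: Zirconium-catalysed syn-carboalumination (Negishi) puts methyl on the internal and aluminium on the terminal carbon, and iodinolysis with retention gives the E-trisubstituted C10=C11 geometry.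

Step 10
Reactants: 13 (1E,3R)-1-iodo-3-(TBSO)-2,6-dimethylhepta-1,5-diene; 14 (S)-trityl glycidyl ether
Product: 16 (2S,4E,6R)-6-(TBSO)-5,9-dimethyl-1-(trityloxy)deca-4,8-dien-2-ol, via alkenyllithium 15 (not isolated)
Conditions: t-BuLi (2 equiv), Et2O, −78 °C; then 14, BF3·OEt2, −78 °C
Reagents that add atoms: none
Why: Iodine–lithium exchange with retention of alkene geometry, then BF3-assisted SN2 opening of the terminal oxirane carbon, forms C9–C10; the C8 carbinol comes unchanged from 14.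

Step 11
Reactants: 16 (2S,4E,6R)-6-(TBSO)-5,9-dimethyl-1-(trityloxy)deca-4,8-dien-2-ol
Product: 17 (2S,4E,6R)-6-(TBSO)-2-(PMBO)-5,9-dimethyl-1-(trityloxy)deca-4,8-diene
Conditions: NaH, PMBCl, Bu4NI (cat.), THF/DMF, 0 °C to rt
Reagents that add atoms: 4-methoxybenzyl chloride, COc1ccc(CCl)cc1
Why: Williamson etherification caps O8 with a base-stable group that cannot migrate, which the Payne step needs; trityl and silyl ethers tolerate the alkoxide.

Step 12
Reactants: 17 (2S,4E,6R)-6-(TBSO)-2-(PMBO)-5,9-dimethyl-1-(trityloxy)deca-4,8-diene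
Product: 18 (2S,4E,6R)-6-(TBSO)-2-(PMBO)-5,9-dimethyldeca-4,8-dien-1-ol
Conditions: p-TsOH·H2O (cat.), MeOH/CH2Cl2, 0 °C
Reagents that add atoms: none
Why: Acid-catalysed solvolysis through the trityl cation frees the primary alcohol, while the PMB ether and the secondary silyl ether should survive the brief cold treatment.

Step 13
Reactants: 18 (2S,4E,6R)-6-(TBSO)-2-(PMBO)-5,9-dimethyldeca-4,8-dien-1-ol
Product: 19 (2S,4E,6R)-6-(TBSO)-2-(PMBO)-5,9-dimethyldeca-4,8-dienal
Conditions: Dess–Martin periodinane, CH2Cl2, 0 °C to rt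
Reagents that add atoms: none
Why: Dess–Martin oxidation gives the α-alkoxy aldehyde without epimerising C8 or moving the β,γ-alkene.

Step 14
Reactants: 19 (2S,4E,6R)-6-(TBSO)-2-(PMBO)-5,9-dimethyldeca-4,8-dienal
Product: 20 (3S,5E,7R)-7-(TBSO)-3-(PMBO)-6,10-dimethylundeca-5,9-dien-1-yne
Conditions: dimethyl (1-diazo-2-oxopropyl)phosphonate, K2CO3, MeOH, 0 °C
Reagents that add atoms: dimethyl (1-diazo-2-oxopropyl)phosphonate, COP(=O)(OC)C(=[N+]=[N-])C(C)=O
Why: Ohira–Bestmann homologation adds C19 and makes C7 an alkyne carbon; run cold, it should preserve the α-alkoxy centre.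

Step 15
Reactants: 20 (3S,5E,7R)-7-(TBSO)-3-(PMBO)-6,10-dimethylundeca-5,9-dien-1-yne
Product: 22 (3S,5E,7R)-2-iodo-3-(PMBO)-7-(TBSO)-6,10-dimethylundeca-1,5,9-triene, via iodoalkenylborane 21 (not isolated)
Conditions: B-iodo-9-BBN, hexane/CH2Cl2, −20 °C; then AcOH, 0 °C
Reagents that add atoms: B-iodo-9-borabicyclo[3.3.1]nonane, IB1C2CCCC1CCC2
Why: Syn-haloboration of the terminal alkyne places iodine on the internal carbon, and protonolysis of the C–B bond gives the 1,1-disubstituted alkenyl iodide (Markovnikov hydroiodination).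

Step 16
Reactants: 22 (3S,5E,7R)-2-iodo-3-(PMBO)-7-(TBSO)-6,10-dimethylundeca-1,5,9-triene; 4 (Z)-6-(TBSO)-4-methylhex-4-enal
Product: 23 (2Z,8S,10E,12R)-8-(PMBO)-1,12-bis(TBSO)-3,11,15-trimethyl-7-methylidenehexadeca-2,10,14-trien-6-ol (C6 epimers)
Conditions: CrCl2 (4 equiv), NiCl2 (1 mol%), DMSO, rt
Reagents that add atoms: none
Why: Nozaki–Hiyama–Kishi coupling forms C6–C7 through a nickel-activated alkenylchromium that adds only to the aldehyde and tolerates the ethers; C6 forms without control and is erased in step 17.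

Step 17
Reactants: 23 C6-epimeric allylic alcohol
Product: 24 (2Z,8S,10E,12R)-8-(PMBO)-1,12-bis(TBSO)-3,11,15-trimethyl-7-methylidenehexadeca-2,10,14-trien-6-one
Conditions: Dess–Martin periodinane, CH2Cl2, 0 °C
Reagents that add atoms: none
Why: Dess–Martin oxidation converges both epimers on one α-methylene ketone under neutral conditions that do not trigger conjugate addition or loss of the γ-alkoxy group.

Step 18
Reactants: 24 α-methylene ketone
Product: 25 (2Z,6R,8S,10E,12R)-8-(PMBO)-1,12-bis(TBSO)-3,11,15-trimethyl-7-methylidenehexadeca-2,10,14-trien-6-ol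
Conditions: (S)-1-methyl-3,3-diphenyltetrahydro-1H,3H-pyrrolo[1,2-c][1,3,2]oxazaborole [(S)-Me-CBS, 0.3 equiv], catecholborane, toluene, −78 °C
Reagents that add atoms: none
Why: Corey–Bakshi–Shibata reduction with the branched alkenyl group as the large substituent should deliver hydride to the face giving the 6R carbinol under catalyst control, 1,2-selectively and without hydroboration.

Step 19
Reactants: 25 (6R)-allylic alcohol
Product: 26 (2Z,6R,7S,8S,10E,12R)-7,19-epoxy-8-(PMBO)-1,12-bis(TBSO)-3,11,15-trimethylhexadeca-2,10,14-trien-6-ol (erythro; oxirane spans C7 and C19)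
Conditions: Ti(OiPr)4 (0.3 equiv), D-(−)-diisopropyl tartrate (0.36 equiv), t-BuOOH, 4 Å molecular sieves, CH2Cl2, −20 °C
Reagents that add atoms: tert-butyl hydroperoxide, CC(C)(C)OO
Why: Sharpless epoxidation directed by the 6R hydroxyl, for which D-(−)-tartrate is the matched ligand, delivers oxygen erythro to O6 and so sets C7 on the methylene face required by the later invertive shift; the trisubstituted alkenes carry no free allylic hydroxyl and stay untouched.

Step 20
Reactants: 26 erythro epoxy alcohol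
Product: 27 (2Z,6S,7R,8S,10E,12R)-7,19-epoxy-8-(PMBO)-1,12-bis(TBSO)-3,11,15-trimethylhexadeca-2,10,14-trien-6-yl 4-nitrobenzoate
Conditions: PPh3, DIAD, 4-nitrobenzoic acid, toluene, 0 °C to rt
Reagents that add atoms: 4-nitrobenzoic acid, OC(=O)c1ccc(cc1)[N+](=O)[O-]
Why: Mitsunobu esterification displaces the activated O6 with SN2 inversion, turning the erythro into the threo series (6R to 6S) without touching C7; the acidic nitrobenzoic acid is chosen for the hindered carbinol.

Step 21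
Reactants: 27 4-nitrobenzoate
Product: 28 (2Z,6S,7S,8S,10E,12R)-7,19-epoxy-8-(PMBO)-1,12-bis(TBSO)-3,11,15-trimethylhexadeca-2,10,14-trien-6-ol (threo)
Conditions: K2CO3 (0.3 equiv), MeOH, 0 °C
Reagents that add atoms: none
Why: Carbonate-catalysed transesterification of the activated ester is fast in cold methanol, where the alkoxide concentration is too low for the oxirane to move appreciably; any 29 formed would simply be carried forward.

Step 22
Reactants: 28 threo 7,19-epoxy-6-ol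
Product: 29 (2Z,6S,7R,8S,10E,12R)-6,7-epoxy-7-(hydroxymethyl)-8-(PMBO)-1,12-bis(TBSO)-3,11,15-trimethylhexadeca-2,10,14-triene
Conditions: KOt-Bu (0.5 equiv), t-BuOH/THF, 0 °C to rt; aqueous NH4Cl
Reagents that add atoms: none
Why: Catalytic tert-butoxide deprotonates the 6S hydroxyl, and the alkoxide attacks C7 of the adjacent C7–C19 oxirane opposite the departing oxygen, forming the C7–O bond of the new C6–C7 oxirane and releasing C19–O as a primary alkoxide that the solvent reprotonates. This is a Payne rearrangement of a 1,2-epoxy-3-ol into the 2,3-epoxy-1-ol with the more substituted ring. The oxirane closes in the 3-exo-tet mode. C7 is the only centre that changes: backside attack inverts it, so its configuration in 29 is dictated by the oxirane face set in step 19, while C6 keeps the configuration set in step 20 and the threo relation of 28 becomes C5 cis to C19 on the new ring. The step needs O6 as the only nucleophile and an equilibrium on the product side: O8 is blocked as a PMB ether with no silyl group within reach of either alkoxide, and the trisubstituted oxirane with a primary alkoxide is favoured over the 1,1-disubstituted oxirane with a secondary alkoxide.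

Step 23
Reactants: 29 PMB-protected epoxy alcohol
Product: 30 (2Z,6S,7S,8S,10E,12R)-6,7-epoxy-7-(hydroxymethyl)-1,12-bis(TBSO)-3,11,15-trimethylhexadeca-2,10,14-trien-8-ol
Conditions: DDQ, CH2Cl2/pH 7 phosphate buffer, 0 °C
Reagents that add atoms: none
Why: Oxidative cleavage of the PMB ether by hydride abstraction and hydrolysis of the oxocarbenium ion frees O8 under neutral conditions that spare the oxirane and the allylic silyl ethers.

Step 24
Reactants: 30 bis-TBS ether
Product: 31 (2Z,6S,7S,8S,10E,12R)-6,7-epoxy-7-(hydroxymethyl)-3,11,15-trimethylhexadeca-2,10,14-triene-1,8,12-triol (CNP0167574.1)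
Conditions: TBAF, AcOH (1:1), THF, 0 °C to rt
Reagents that add atoms: none
Why: Fluoride-mediated desilylation buffered with acetic acid removes both TBS groups without generating free alkoxides, which could otherwise move the oxirane toward O8 or O19.

**Compound list**
1 | nerol | CC(C)=CCC/C(C)=C\CO | starting material
2 | neryl TBS ether | CC(C)=CCC/C(C)=C\CO[Si](C)(C)C(C)(C)C | intermediate
3 | (Z)-6,7-epoxy-1-(TBSO)-3,7-dimethyloct-2-ene (racemic) | CC1(C)OC1CC/C(C)=C\CO[Si](C)(C)C(C)(C)C | intermediate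
4 | (Z)-6-(TBSO)-4-methylhex-4-enal | O=CCC/C(C)=C\CO[Si](C)(C)C(C)(C)C | intermediate
5 | (S)-glycidol | OC[C@H]1CO1 | starting material
6 | 2-methyl-1-propenylmagnesium bromide | CC(C)=C[Mg]Br | starting material
7 | (R)-6-methylhept-5-ene-1,2-diol | OC[C@H](O)CC=C(C)C | intermediate
8 | (R)-1,2-bis(TBSO)-6-methylhept-5-ene | CC(C)(C)[Si](C)(C)OC[C@H](O[Si](C)(C)C(C)(C)C)CC=C(C)C | intermediate
9 | (R)-2-(TBSO)-6-methylhept-5-en-1-ol | OC[C@H](O[Si](C)(C)C(C)(C)C)CC=C(C)C | intermediate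
10 | (R)-2-(TBSO)-6-methylhept-5-enal | O=C[C@H](O[Si](C)(C)C(C)(C)C)CC=C(C)C | intermediate
11 | (R)-3-(TBSO)-6-methylhept-5-en-1-yne | C#C[C@H](O[Si](C)(C)C(C)(C)C)CC=C(C)C | intermediate
12 | dimethyl[(1E,3R)-3-(TBSO)-2,6-dimethylhepta-1,5-dienyl]alane | C[Al](C)/C=C(C)/[C@H](O[Si](C)(C)C(C)(C)C)CC=C(C)C | intermediate (not isolated)
13 | (1E,3R)-1-iodo-3-(TBSO)-2,6-dimethylhepta-1,5-diene | I/C=C(C)/[C@H](O[Si](C)(C)C(C)(C)C)CC=C(C)C | intermediate
14 | (S)-trityl glycidyl ether [trityl ether of (R)-glycidol] | C(c1ccccc1)(c1ccccc1)(c1ccccc1)OC[C@@H]1CO1 | starting material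
15 | (1E,3R)-3-(TBSO)-2,6-dimethylhepta-1,5-dienyllithium | [Li]/C=C(C)/[C@H](O[Si](C)(C)C(C)(C)C)CC=C(C)C | intermediate (not isolated)
16 | (2S,4E,6R)-6-(TBSO)-5,9-dimethyl-1-(trityloxy)deca-4,8-dien-2-ol | C(c1ccccc1)(c1ccccc1)(c1ccccc1)OC[C@@H](O)C/C=C(C)/[C@H](O[Si](C)(C)C(C)(C)C)CC=C(C)C | intermediate
17 | (2S,4E,6R)-6-(TBSO)-2-(PMBO)-5,9-dimethyl-1-(trityloxy)deca-4,8-diene | C(c1ccccc1)(c1ccccc1)(c1ccccc1)OC[C@@H](OCc1ccc(OC)cc1)C/C=C(C)/[C@H](O[Si](C)(C)C(C)(C)C)CC=C(C)C | intermediate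
18 | (2S,4E,6R)-6-(TBSO)-2-(PMBO)-5,9-dimethyldeca-4,8-dien-1-ol | OC[C@@H](OCc1ccc(OC)cc1)C/C=C(C)/[C@H](O[Si](C)(C)C(C)(C)C)CC=C(C)C | intermediate
19 | (2S,4E,6R)-6-(TBSO)-2-(PMBO)-5,9-dimethyldeca-4,8-dienal | O=C[C@@H](OCc1ccc(OC)cc1)C/C=C(C)/[C@H](O[Si](C)(C)C(C)(C)C)CC=C(C)C | intermediate
20 | (3S,5E,7R)-7-(TBSO)-3-(PMBO)-6,10-dimethylundeca-5,9-dien-1-yne | C#C[C@@H](OCc1ccc(OC)cc1)C/C=C(C)/[C@H](O[Si](C)(C)C(C)(C)C)CC=C(C)C | intermediate
21 | B-[(1Z,3S,5E,7R)-2-iodo-3-(PMBO)-7-(TBSO)-6,10-dimethylundeca-1,5,9-trienyl]-9-BBN | I/C(=C\B1C2CCCC1CCC2)[C@@H](OCc1ccc(OC)cc1)C/C=C(C)/[C@H](O[Si](C)(C)C(C)(C)C)CC=C(C)C | intermediate (not isolated)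
22 | (3S,5E,7R)-2-iodo-3-(PMBO)-7-(TBSO)-6,10-dimethylundeca-1,5,9-triene | C=C(I)[C@@H](OCc1ccc(OC)cc1)C/C=C(C)/[C@H](O[Si](C)(C)C(C)(C)C)CC=C(C)C | intermediate
23 | (2Z,8S,10E,12R)-8-(PMBO)-1,12-bis(TBSO)-3,11,15-trimethyl-7-methylidenehexadeca-2,10,14-trien-6-ol (C6 epimers) | C=C([C@@H](OCc1ccc(OC)cc1)C/C=C(C)/[C@H](O[Si](C)(C)C(C)(C)C)CC=C(C)C)C(O)CC/C(C)=C\CO[Si](C)(C)C(C)(C)C | intermediate
24 | (2Z,8S,10E,12R)-8-(PMBO)-1,12-bis(TBSO)-3,11,15-trimethyl-7-methylidenehexadeca-2,10,14-trien-6-one | C=C([C@@H](OCc1ccc(OC)cc1)C/C=C(C)/[C@H](O[Si](C)(C)C(C)(C)C)CC=C(C)C)C(=O)CC/C(C)=C\CO[Si](C)(C)C(C)(C)C | intermediate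
25 | (2Z,6R,8S,10E,12R)-8-(PMBO)-1,12-bis(TBSO)-3,11,15-trimethyl-7-methylidenehexadeca-2,10,14-trien-6-ol | C=C([C@@H](OCc1ccc(OC)cc1)C/C=C(C)/[C@H](O[Si](C)(C)C(C)(C)C)CC=C(C)C)[C@H](O)CC/C(C)=C\CO[Si](C)(C)C(C)(C)C | intermediate
26 | (2Z,6R,7S,8S,10E,12R)-7,19-epoxy-8-(PMBO)-1,12-bis(TBSO)-3,11,15-trimethylhexadeca-2,10,14-trien-6-ol (erythro) | CC(C)=CC[C@@H](O[Si](C)(C)C(C)(C)C)/C(C)=C/C[C@H](OCc1ccc(OC)cc1)[C@]1(CO1)[C@H](O)CC/C(C)=C\CO[Si](C)(C)C(C)(C)C | intermediate
27 | (2Z,6S,7R,8S,10E,12R)-7,19-epoxy-8-(PMBO)-1,12-bis(TBSO)-3,11,15-trimethylhexadeca-2,10,14-trien-6-yl 4-nitrobenzoate | CC(C)=CC[C@@H](O[Si](C)(C)C(C)(C)C)/C(C)=C/C[C@H](OCc1ccc(OC)cc1)[C@]1(CO1)[C@@H](OC(=O)c1ccc(cc1)[N+](=O)[O-])CC/C(C)=C\CO[Si](C)(C)C(C)(C)C | intermediate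
28 | (2Z,6S,7S,8S,10E,12R)-7,19-epoxy-8-(PMBO)-1,12-bis(TBSO)-3,11,15-trimethylhexadeca-2,10,14-trien-6-ol (threo; Payne precursor) | CC(C)=CC[C@@H](O[Si](C)(C)C(C)(C)C)/C(C)=C/C[C@H](OCc1ccc(OC)cc1)[C@]1(CO1)[C@@H](O)CC/C(C)=C\CO[Si](C)(C)C(C)(C)C | intermediate
29 | (2Z,6S,7R,8S,10E,12R)-6,7-epoxy-7-(hydroxymethyl)-8-(PMBO)-1,12-bis(TBSO)-3,11,15-trimethylhexadeca-2,10,14-triene (Payne product) | CC(C)=CC[C@@H](O[Si](C)(C)C(C)(C)C)/C(C)=C/C[C@H](OCc1ccc(OC)cc1)[C@]1(CO)O[C@H]1CC/C(C)=C\CO[Si](C)(C)C(C)(C)C | intermediate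
30 | (2Z,6S,7S,8S,10E,12R)-6,7-epoxy-7-(hydroxymethyl)-1,12-bis(TBSO)-3,11,15-trimethylhexadeca-2,10,14-trien-8-ol | CC(C)=CC[C@@H](O[Si](C)(C)C(C)(C)C)/C(C)=C/C[C@H](O)[C@]1(CO)O[C@H]1CC/C(C)=C\CO[Si](C)(C)C(C)(C)C | intermediate
31 | (2Z,6S,7S,8S,10E,12R)-6,7-epoxy-7-(hydroxymethyl)-3,11,15-trimethylhexadeca-2,10,14-triene-1,8,12-triol (CNP0167574.1) | CC(C)=CC[C@@H](O)/C(C)=C/C[C@H](O)[C@]1(CO)O[C@H]1CC/C(C)=C\CO | target

**Count**
Total: 24 steps. Longest linear sequence: 21 steps (steps 4 to 24, from (S)-glycidol). The nerol branch (steps 1 to 3) joins at step 16.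

**Steps most likely to fail**

Step 20 (Mitsunobu inversion). The displacement at C6 may be slow next to the fully substituted oxirane carbon, so elimination toward C5 or acyl transfer with retention could compete. The fallback sets the oxirane face from the other carbinol instead of inverting C6. It sets out from enone 24: reduction with the (R)-configured oxazaborolidine and catecholborane would give the 6S allylic alcohol F1; Ac2O, pyridine and 4-dimethylaminopyridine the 6-acetate F2; DDQ in buffered wet CH2Cl2 the 8-hydroxy acetate F3. Ti(OiPr)4, L-(+)-diisopropyl tartrate and t-BuOOH, now directed by the 8S hydroxyl (matched; erythro to C8 is threo to C6), would give the 7,19-epoxy acetate F4. 4-Methoxybenzyl trichloroacetimidate with catalytic La(OTf)3 would give the 8-PMB ether F5, and K2CO3 in MeOH at 0 °C would remove the acetate and rejoin the route at 28.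

Step 15 (haloboration and protonolysis). The Lewis-acidic iodoborane may cleave the propargylic PMB ether or a silyl ether before it adds to the alkyne, and boron may not go cleanly to the terminal carbon. The fallback avoids the alkyne and sets out from aldehyde 19: MeMgBr would give the secondary carbinol F6, Dess–Martin oxidation the methyl ketone F7, and kinetic enolisation with KN(SiMe3)2 at −78 °C followed by PhNTf2 the enol triflate F8. F8 would enter the CrCl2/NiCl2 coupling with 4 and come back to the route at 23.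

Step 23 (oxidative PMB removal). The benzylic oxocarbenium ion may be trapped by the neighbouring C19 hydroxyl to give a cyclic anisylidene acetal, or be overoxidised to a benzoate, instead of being hydrolysed. The fallback removes the participating hydroxyl first. It sets out from 29: TBSCl and imidazole would give the 19-silyl ether F9, DDQ in buffered wet CH2Cl2 the 8-ol F10, and the buffered fluoride of step 24 would then remove all three silyl groups and come back to the route at 31.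

Further compounds
F1 | step 20 | (2Z,6S,8S,10E,12R)-8-(PMBO)-1,12-bis(TBSO)-3,11,15-trimethyl-7-methylidenehexadeca-2,10,14-trien-6-ol | C=C([C@@H](OCc1ccc(OC)cc1)C/C=C(C)/[C@H](O[Si](C)(C)C(C)(C)C)CC=C(C)C)[C@@H](O)CC/C(C)=C\CO[Si](C)(C)C(C)(C)C
F2 | step 20 | 6-acetate of F1 | C=C([C@@H](OCc1ccc(OC)cc1)C/C=C(C)/[C@H](O[Si](C)(C)C(C)(C)C)CC=C(C)C)[C@@H](OC(C)=O)CC/C(C)=C\CO[Si](C)(C)C(C)(C)C
F3 | step 20 | (6S,8S)-8-hydroxy-1,12-bis(TBSO)-7-methylidene 6-acetate | C=C([C@@H](O)C/C=C(C)/[C@H](O[Si](C)(C)C(C)(C)C)CC=C(C)C)[C@@H](OC(C)=O)CC/C(C)=C\CO[Si](C)(C)C(C)(C)C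
F4 | step 20 | 7,19-epoxy-8-hydroxy-1,12-bis(TBSO) 6-acetate (C6, C7, C8 and C12 as in 28) | CC(C)=CC[C@@H](O[Si](C)(C)C(C)(C)C)/C(C)=C/C[C@H](O)[C@]1(CO1)[C@@H](OC(C)=O)CC/C(C)=C\CO[Si](C)(C)C(C)(C)C
F5 | step 20 | 6-acetate of 28 | CC(C)=CC[C@@H](O[Si](C)(C)C(C)(C)C)/C(C)=C/C[C@H](OCc1ccc(OC)cc1)[C@]1(CO1)[C@@H](OC(C)=O)CC/C(C)=C\CO[Si](C)(C)C(C)(C)C
F6 | step 15 | (3S,5E,7R)-7-(TBSO)-3-(PMBO)-6,10-dimethylundeca-5,9-dien-2-ol (C2 epimers) | CC(O)[C@@H](OCc1ccc(OC)cc1)C/C=C(C)/[C@H](O[Si](C)(C)C(C)(C)C)CC=C(C)C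
F7 | step 15 | (3S,5E,7R)-7-(TBSO)-3-(PMBO)-6,10-dimethylundeca-5,9-dien-2-one | CC(=O)[C@@H](OCc1ccc(OC)cc1)C/C=C(C)/[C@H](O[Si](C)(C)C(C)(C)C)CC=C(C)C
F8 | step 15 | (3S,5E,7R)-7-(TBSO)-3-(PMBO)-6,10-dimethylundeca-1,5,9-trien-2-yl trifluoromethanesulfonate | C=C(OS(=O)(=O)C(F)(F)F)[C@@H](OCc1ccc(OC)cc1)C/C=C(C)/[C@H](O[Si](C)(C)C(C)(C)C)CC=C(C)C
F9 | step 23 | 19-O-TBS ether of 29 | CC(C)=CC[C@@H](O[Si](C)(C)C(C)(C)C)/C(C)=C/C[C@H](OCc1ccc(OC)cc1)[C@]1(CO[Si](C)(C)C(C)(C)C)O[C@H]1CC/C(C)=C\CO[Si](C)(C)C(C)(C)C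
F10 | step 23 | 19-O-TBS ether of 30 | CC(C)=CC[C@@H](O[Si](C)(C)C(C)(C)C)/C(C)=C/C[C@H](O)[C@]1(CO[Si](C)(C)C(C)(C)C)O[C@H]1CC/C(C)=C\CO[Si](C)(C)C(C)(C)C
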